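**Retrosynthetic overview**
1. Last disconnection: the C(sp)–C(sp2) bond of the (E)-enyne in the C6 side chain. This gives terminal-alkyne acid 18 (C12: complete 1,2-dioxane, both stereocentres, free CO2H) and (E)-1-iodoundeca-1,10-diene 21 (C11), joined by a Sonogashira coupling as the final step.
2. Enabling feature: three CH2 groups separate the enyne from ring carbon C6. The ring O1–O2 bond lies between the fully substituted ketal carbon C6 (no α-H) and C3, whose side chain is a carboxylate under the coupling conditions. The peroxide should therefore tolerate Pd/Cu/amine while the alkyne C–H and the alkenyl C–I react.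
3. The 1,2-dioxane (the only ring) is closed by 6-exo-tet attack of a hydroperoxyketal on a secondary mesylate. The hydroperoxyketal comes from alkene-selective ozonolysis of a 1,1-disubstituted alkene in MeOH. C3 is set by inversion, C6 by anomeric equilibration in acidic MeOH.
4. Acyclic precursor: (S)-epoxide 4 (hydrolytic kinetic resolution) opened by a 2-substituted allyl Grignard reagent built on 3-chloro-2-(chloromethyl)prop-1-ene as a two-directional linchpin.
5. Iodide 21: Takai olefination of dec-9-enal.

Key step: step 13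

Remark on the chemistry: the target is read as the (3S,6R)-1,2-dioxane, in which the C6 methoxy group is cis to the C3 CH2CO2H group (chair with axial OMe and both carbon substituents equatorial). This is assumed to be the thermodynamically preferred C6 epimer, and step 9 relies on it.

**Route**

Step 1
Reactants: 1 but-3-en-1-ol
Product: 2 tert-butyl(but-3-en-1-yloxy)dimethylsilane
Conditions: TBSCl, imidazole, CH2Cl2, 0 °C → rt
Reagents that add atoms: tert-butyldimethylsilyl chloride, CC(C)(C)[Si](C)(C)Cl
Why: Imidazole-promoted silylation of a primary alcohol masks the future carboxyl carbon as a robust silyl ether; no stereocentre is involved.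

Step 2
Reactants: 2 tert-butyl(but-3-en-1-yloxy)dimethylsilane
Product: 3 rac-tert-butyldimethyl[2-(oxiran-2-yl)ethoxy]silane
Conditions: mCPBA, NaHCO3, CH2Cl2, 0 °C → rt
Reagents that add atoms: 3-chloroperoxybenzoic acid, OOC(=O)c1cccc(Cl)c1
Why: Prilezhaev epoxidation of the monosubstituted alkene should give the racemic terminal epoxide, the silyl ether being inert to the buffered peracid.

Step 3
Reactants: 3 rac-tert-butyldimethyl[2-(oxiran-2-yl)ethoxy]silane
Product: 4 (S)-tert-butyldimethyl[2-(oxiran-2-yl)ethoxy]silane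
Conditions: (S,S)-(salen)Co(III)OAc (0.5 mol %), H2O (0.55 equiv), THF, 0 °C → rt; distillation
Reagents that add atoms: none
Why: Jacobsen hydrolytic kinetic resolution, in which the (S,S)-catalyst (the antipode that hydrolyses the (R)-epoxide) should leave the (S)-epoxide in high enantiomeric purity; this catalyst-controlled carbon becomes C3 of the dioxane.

Step 4
Reactants: 5 (4-bromobut-1-yn-1-yl)trimethylsilane; 6 3-chloro-2-(chloromethyl)prop-1-ene
Product: 8 [6-(chloromethyl)hept-6-en-1-yn-1-yl]trimethylsilane, via homopropargyl Grignard reagent 7 (not isolated)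
Conditions: Mg, THF, rt; then 6 (3 equiv), Li2CuCl4 (3 mol %), THF, −20 → 0 °C
Reagents that add atoms: none
Why: Copper-catalysed Grignard allylic substitution (Kochi-type coupling) on the symmetric dichloride, where SN2 and SN2' attack give the same product and the excess of 6 should hold back double substitution.

Step 5
Reactants: 8 [6-(chloromethyl)hept-6-en-1-yn-1-yl]trimethylsilane; 4 (S)-tert-butyldimethyl[2-(oxiran-2-yl)ethoxy]silane
Product: 10 (3R)-1-[(tert-butyldimethylsilyl)oxy]-6-methylidene-11-(trimethylsilyl)undec-10-yn-3-ol, via allylic Grignard reagent 9 (not isolated)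
Conditions: Mg (excess), THF, 0 °C, slow addition of 8; then CuI (10 mol %), 4, −30 → 0 °C; aqueous work-up
Reagents that add atoms: none
Why: Copper-catalysed opening of the terminal epoxide at its CH2 carbon by a 2-substituted allyl Grignard reagent whose two termini are equivalent, so no regioisomer can arise; the stereocentre is untouched (its descriptor changes from S to R only through CIP priorities), and low temperature should suppress Wurtz coupling and magnesium-ene cyclisation.

Step 6
Reactants: 10 (3R)-1-[(tert-butyldimethylsilyl)oxy]-6-methylidene-11-(trimethylsilyl)undec-10-yn-3-ol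
Product: 11 (3R)-1-[(tert-butyldimethylsilyl)oxy]-6-methylidene-11-(trimethylsilyl)undec-10-yn-3-yl methanesulfonate
Conditions: MsCl, Et3N, CH2Cl2, 0 °C
Reagents that add atoms: methanesulfonyl chloride, CS(=O)(=O)Cl
Why: O-Sulfonylation of the secondary alcohol proceeds at oxygen with retention and installs the leaving group for the later peroxide ring closure.

Step 7
Reactants: 11 (3R)-1-[(tert-butyldimethylsilyl)oxy]-6-methylidene-11-(trimethylsilyl)undec-10-yn-3-yl methanesulfonate
Product: 13 (3R,6RS)-1-[(tert-butyldimethylsilyl)oxy]-6-hydroperoxy-6-methoxy-11-(trimethylsilyl)undec-10-yn-3-yl methanesulfonate, via carbonyl oxide 12 (not isolated)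
Conditions: O3, CH2Cl2/MeOH (4:1), Sudan Red 7B end-point, −78 °C; N2 purge; concentration below 25 °C, no reductant
Reagents that add atoms: ozone, [O-][O+]=O; methanol, CO
Why: Criegee ozonolysis in methanol, in which the primary ozonide of the 1,1-disubstituted alkene should fragment to formaldehyde and the more substituted carbonyl oxide, which methanol traps as the α-methoxy hydroperoxide; the silyl alkyne reacts far more slowly with ozone than the alkene, and C6 is formed as both epimers.

Step 8
Reactants: 13 (3R,6RS)-1-[(tert-butyldimethylsilyl)oxy]-6-hydroperoxy-6-methoxy-11-(trimethylsilyl)undec-10-yn-3-yl methanesulfonate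
Product: 14 tert-butyl{2-[(3S,6RS)-6-methoxy-6-[5-(trimethylsilyl)pent-4-yn-1-yl]-1,2-dioxan-3-yl]ethoxy}dimethylsilane
Conditions: KOtBu (1.1 equiv), 18-crown-6, THF (0.01 M), 0 °C
Reagents that add atoms: none
Why: Intramolecular alkylation of a hydroperoxyketal (6-exo-tet SN2), in which the weakly basic α-effect peroxy anion displaces the secondary mesylate with inversion and so converts the (R)-sulfonate into the (3S) C–O–O centre; the tertiary hydroperoxyketal has no α-hydrogen and cannot undergo Kornblum–DeLaMare fragmentation, and any premature loss of the alkynyl silyl group is harmless because step 9 removes it anyway.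

Step 9
Reactants: 14 tert-butyl{2-[(3S,6RS)-6-methoxy-6-[5-(trimethylsilyl)pent-4-yn-1-yl]-1,2-dioxan-3-yl]ethoxy}dimethylsilane
Product: 16 2-[(3S,6R)-6-methoxy-6-(pent-4-yn-1-yl)-1,2-dioxan-3-yl]ethan-1-ol, via silylalkyne alcohol 15 (not isolated)
Conditions: CSA (0.2 equiv), MeOH, rt, until the C6 epimer ratio is constant; then K2CO3 (2 equiv), MeOH, 0 °C → rt
Reagents that add atoms: methanol, CO (the C6 methoxy group is exchanged with the solvent)
Why: Acid-catalysed methanolysis should cleave the primary TBS ether and reversibly ionise the peroxyketal to a peroxycarbenium ion, so that C6 equilibrates (ketal anomerisation under thermodynamic control by C3) to the epimer with axial OMe and both carbon substituents equatorial, which is 6R; methanolic carbonate then cleaves the C(sp)–Si bond.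

Step 10
Reactants: 16 2-[(3S,6R)-6-methoxy-6-(pent-4-yn-1-yl)-1,2-dioxan-3-yl]ethan-1-ol
Product: 18 2-[(3S,6R)-6-methoxy-6-(pent-4-yn-1-yl)-1,2-dioxan-3-yl]acetic acid, via dioxanyl acetaldehyde 17 (not isolated)
Conditions: TEMPO (0.2 equiv), PhI(OAc)2 (2.5 equiv), MeCN/pH 7 phosphate buffer (1:1), rt
Reagents that add atoms: water, O
Why: TEMPO/PhI(OAc)2 oxidation of a primary alcohol through the aldehyde hydrate to the acid (Epp–Widlanski conditions); the oxoammonium oxidant should leave the dialkyl peroxide and the terminal alkyne untouched, and the buffer protects the peroxyketal and keeps the β-peroxy aldehyde from eliminating.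

Step 11
Reactants: 19 dec-9-en-1-ol
Product: 20 dec-9-enal
Conditions: TEMPO (0.1 equiv), PhI(OAc)2 (1.1 equiv), CH2Cl2, rt
Reagents that add atoms: none
Why: Anhydrous TEMPO/PhI(OAc)2 oxidation should stop at the aldehyde and leaves the terminal alkene untouched.

Step 12
Reactants: 20 dec-9-enal
Product: 21 (E)-1-iodoundeca-1,10-diene
Conditions: CrCl2 (6 equiv), CHI3 (2 equiv), dioxane/THF (6:1), 0 °C → rt; residual Z isomer removed on AgNO3-impregnated silica
Reagents that add atoms: iodoform, IC(I)I
Why: Takai olefination, in which the geminal dichromium species from iodoform adds to the aldehyde and eliminates through the arrangement that places the alkyl chain and iodine anti, so the E alkenyl iodide should predominate (dioxane as co-solvent raises the E preference).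

Step 13
Reactants: 18 2-[(3S,6R)-6-methoxy-6-(pent-4-yn-1-yl)-1,2-dioxan-3-yl]acetic acid; 21 (E)-1-iodoundeca-1,10-diene (1.2 equiv)
Product: 22 2-[(3S,6R)-6-[(6E)-hexadeca-6,15-dien-4-yn-1-yl]-6-methoxy-1,2-dioxan-3-yl]acetic acid (target)
Conditions: Pd(PPh3)4 (5 mol %), CuI (10 mol %), i-Pr2NH (5 equiv), degassed THF, rt, dark
Reagents that add atoms: none
Why: Sonogashira coupling: Pd(0) inserts into the C–I bond of 21 with retention, the copper acetylide formed from the terminal alkyne of 18 (present as its ammonium carboxylate) transmetalates, and reductive elimination forms the C(sp)–C(sp2) bond of the enyne, joining a C12 and a C11 fragment in the last step with no protecting group left to remove. The closest known reaction type is the Pd/Cu alkynylation of alkenyl iodides carried out on substrates that contain a dialkyl peroxide or an unprotected carboxylic acid. No ring is closed and no stereocentre is formed; the E geometry is carried over from 21 by stereoretentive oxidative addition, and the (3S,6R) centres are spectators. The selectivity needed is C–I over O–O: oxidative addition to an alkenyl iodide is fast at room temperature, whereas the O1–O2 bond is shielded by the fully substituted C6 and sits five atoms from the alkyne, and the carboxylate form of the acid cannot open the C3–O2 bond by E1cB elimination. Degassing should suppress oxidative alkyne homocoupling, and the terminal alkene of 21 has no Heck pathway at room temperature.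

**Compound list**
1 | but-3-en-1-ol | C=CCCO | starting material
2 | tert-butyl(but-3-en-1-yloxy)dimethylsilane | C=CCCO[Si](C)(C)C(C)(C)C | intermediate
3 | rac-tert-butyldimethyl[2-(oxiran-2-yl)ethoxy]silane | CC(C)(C)[Si](C)(C)OCCC1CO1 | intermediate
4 | (S)-tert-butyldimethyl[2-(oxiran-2-yl)ethoxy]silane | CC(C)(C)[Si](C)(C)OCC[C@H]1CO1 | intermediate
5 | (4-bromobut-1-yn-1-yl)trimethylsilane | C[Si](C)(C)C#CCCBr | starting material
6 | 3-chloro-2-(chloromethyl)prop-1-ene | C=C(CCl)CCl | starting material
7 | [4-(trimethylsilyl)but-3-yn-1-yl]magnesium bromide (not isolated) | C[Si](C)(C)C#CCC[Mg]Br | intermediate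
8 | [6-(chloromethyl)hept-6-en-1-yn-1-yl]trimethylsilane | C[Si](C)(C)C#CCCCC(=C)CCl | intermediate
9 | chloro[2-methylidene-7-(trimethylsilyl)hept-6-yn-1-yl]magnesium (not isolated) | C[Si](C)(C)C#CCCCC(=C)C[Mg]Cl | intermediate
10 | (3R)-1-[(tert-butyldimethylsilyl)oxy]-6-methylidene-11-(trimethylsilyl)undec-10-yn-3-ol | C[Si](C)(C)C#CCCCC(=C)CC[C@@H](O)CCO[Si](C)(C)C(C)(C)C | intermediate
11 | (3R)-1-[(tert-butyldimethylsilyl)oxy]-6-methylidene-11-(trimethylsilyl)undec-10-yn-3-yl methanesulfonate | C[Si](C)(C)C#CCCCC(=C)CC[C@@H](OS(C)(=O)=O)CCO[Si](C)(C)C(C)(C)C | intermediate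
12 | carbonyl oxide at C6 of the mesylate (not isolated) | C[Si](C)(C)C#CCCCC(=[O+][O-])CC[C@@H](OS(C)(=O)=O)CCO[Si](C)(C)C(C)(C)C | intermediate
13 | (3R,6RS)-1-[(tert-butyldimethylsilyl)oxy]-6-hydroperoxy-6-methoxy-11-(trimethylsilyl)undec-10-yn-3-yl methanesulfonate (both C6 epimers) | C[Si](C)(C)C#CCCCC(OC)(OO)CC[C@@H](OS(C)(=O)=O)CCO[Si](C)(C)C(C)(C)C | intermediate
14 | tert-butyl{2-[(3S,6RS)-6-methoxy-6-[5-(trimethylsilyl)pent-4-yn-1-yl]-1,2-dioxan-3-yl]ethoxy}dimethylsilane (both C6 epimers) | C[Si](C)(C)C#CCCCC1(OC)CC[C@@H](CCO[Si](C)(C)C(C)(C)C)OO1 | intermediate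
15 | 2-{(3S,6R)-6-methoxy-6-[5-(trimethylsilyl)pent-4-yn-1-yl]-1,2-dioxan-3-yl}ethan-1-ol (not isolated) | C[Si](C)(C)C#CCCC[C@]1(OC)CC[C@@H](CCO)OO1 | intermediate
16 | 2-[(3S,6R)-6-methoxy-6-(pent-4-yn-1-yl)-1,2-dioxan-3-yl]ethan-1-ol | C#CCCC[C@]1(OC)CC[C@@H](CCO)OO1 | intermediate
17 | 2-[(3S,6R)-6-methoxy-6-(pent-4-yn-1-yl)-1,2-dioxan-3-yl]acetaldehyde (not isolated) | C#CCCC[C@]1(OC)CC[C@@H](CC=O)OO1 | intermediate
18 | 2-[(3S,6R)-6-methoxy-6-(pent-4-yn-1-yl)-1,2-dioxan-3-yl]acetic acid | C#CCCC[C@]1(OC)CC[C@@H](CC(=O)O)OO1 | intermediate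
19 | dec-9-en-1-ol | C=CCCCCCCCCO | starting material
20 | dec-9-enal | C=CCCCCCCCC=O | intermediate
21 | (E)-1-iodoundeca-1,10-diene | C=CCCCCCCC/C=C/I | intermediate
22 | 2-[(3S,6R)-6-[(6E)-hexadeca-6,15-dien-4-yn-1-yl]-6-methoxy-1,2-dioxan-3-yl]acetic acid | C=CCCCCCCC/C=C/C#CCCC[C@]1(OC)CC[C@@H](CC(=O)O)OO1 | target

**Summary**
Total step count: 13.
Longest linear sequence: 10 steps (1, 2, 3, 5, 6, 7, 8, 9, 10, 13).

**Steps most likely to fail**

Step 13. What may go wrong: reduction or cleavage of the O–O bond by Pd(0) or Cu(I), amine-induced fragmentation of the dioxane, oxidative homocoupling of the alkyne, or slow transmetalation because the carboxylate binds copper. The fallback reverses the polarity of the coupling and uses neither copper nor amine; it sets out from 18 and 21 and comes back at 22. Acid 18 would be esterified (TMSCHN2, MeOH/toluene, 0 °C) to methyl 2-[(3S,6R)-6-methoxy-6-(pent-4-yn-1-yl)-1,2-dioxan-3-yl]acetate F1. Its terminal alkyne would be brominated (NBS, cat. AgNO3, acetone, rt) to methyl 2-[(3S,6R)-6-(5-bromopent-4-yn-1-yl)-6-methoxy-1,2-dioxan-3-yl]acetate F2. Iodide 21 would be converted by iodine–lithium exchange (t-BuLi, Et2O, −78 °C) and trapping with 2-isopropoxy-4,4,5,5-tetramethyl-1,3,2-dioxaborolane into (E)-2-(undeca-1,10-dien-1-yl)-4,4,5,5-tetramethyl-1,3,2-dioxaborolane F3. Suzuki–Miyaura coupling of F2 with F3 (Pd(dppf)Cl2, K3PO4, THF/H2O, rt) should give methyl 2-[(3S,6R)-6-[(6E)-hexadeca-6,15-dien-4-yn-1-yl]-6-methoxy-1,2-dioxan-3-yl]acetate F4, and saponification (LiOH, THF/H2O, 0 °C) should give 22.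

Step 8. What may go wrong: E2 elimination of the secondary mesylate or intermolecular alkylation outrunning the 6-exo closure, and base-induced decomposition of the hydroperoxyketal. The fallback forms the C3–O bond first and closes the ring by ketalisation; it sets out from 11 and comes back at 14. The mesylate of 11 would be displaced with inversion by 2-methoxyprop-2-yl hydroperoxide (CsOH·H2O, DMF, 0 °C) to give tert-butyldimethyl{[(3S)-3-[(2-methoxypropan-2-yl)peroxy]-6-methylidene-11-(trimethylsilyl)undec-10-yn-1-yl]oxy}silane F5. Ozonolysis with reductive work-up (O3, CH2Cl2/MeOH, −78 °C; then Me2S) would give (9S)-11-[(tert-butyldimethylsilyl)oxy]-9-[(2-methoxypropan-2-yl)peroxy]-1-(trimethylsilyl)undec-1-yn-6-one F6. Brief CSA/MeOH treatment would release (9S)-11-[(tert-butyldimethylsilyl)oxy]-9-hydroperoxy-1-(trimethylsilyl)undec-1-yn-6-one F7, which should add to its own ketone and be converted under the same acidic methanol into the methyl peroxyketal 14; step 9 then continues unchanged.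

Step 9. What may go wrong: slow or incomplete anomerisation at C6, acid-induced opening or hydrolysis of the peroxyketal, or fragmentation of the ring after the switch to carbonate. The fallback gives up equilibration for fluoride deprotection and separation; it sets out from 14 and comes back at 16. Both silyl groups would be removed with TBAF buffered with AcOH (THF, 0 °C → rt), which does not touch C6, and the two C6 epimers would be separated by chromatography at the alcohol stage. Alcohol 16 continues into step 10; the epimer 2-[(3S,6S)-6-methoxy-6-(pent-4-yn-1-yl)-1,2-dioxan-3-yl]ethan-1-ol F8 would be resubmitted separately to CSA/MeOH or set aside.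

Further compounds
F1 | step 13 | methyl 2-[(3S,6R)-6-methoxy-6-(pent-4-yn-1-yl)-1,2-dioxan-3-yl]acetate | C#CCCC[C@]1(OC)CC[C@@H](CC(=O)OC)OO1
F2 | step 13 | methyl 2-[(3S,6R)-6-(5-bromopent-4-yn-1-yl)-6-methoxy-1,2-dioxan-3-yl]acetate | BrC#CCCC[C@]1(OC)CC[C@@H](CC(=O)OC)OO1
F3 | step 13 | (E)-2-(undeca-1,10-dien-1-yl)-4,4,5,5-tetramethyl-1,3,2-dioxaborolane | C=CCCCCCCC/C=C/B1OC(C)(C)C(C)(C)O1
F4 | step 13 | methyl 2-[(3S,6R)-6-[(6E)-hexadeca-6,15-dien-4-yn-1-yl]-6-methoxy-1,2-dioxan-3-yl]acetate | C=CCCCCCCC/C=C/C#CCCC[C@]1(OC)CC[C@@H](CC(=O)OC)OO1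
F5 | step 8 | tert-butyldimethyl{[(3S)-3-[(2-methoxypropan-2-yl)peroxy]-6-methylidene-11-(trimethylsilyl)undec-10-yn-1-yl]oxy}silane | C[Si](C)(C)C#CCCCC(=C)CC[C@H](OOC(C)(C)OC)CCO[Si](C)(C)C(C)(C)C
F6 | step 8 | (9S)-11-[(tert-butyldimethylsilyl)oxy]-9-[(2-methoxypropan-2-yl)peroxy]-1-(trimethylsilyl)undec-1-yn-6-one | C[Si](C)(C)C#CCCCC(=O)CC[C@H](OOC(C)(C)OC)CCO[Si](C)(C)C(C)(C)C
F7 | step 8 | (9S)-11-[(tert-butyldimethylsilyl)oxy]-9-hydroperoxy-1-(trimethylsilyl)undec-1-yn-6-one | C[Si](C)(C)C#CCCCC(=O)CC[C@H](OO)CCO[Si](C)(C)C(C)(C)C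
F8 | step 9 | 2-[(3S,6S)-6-methoxy-6-(pent-4-yn-1-yl)-1,2-dioxan-3-yl]ethan-1-ol | C#CCCC[C@@]1(OC)CC[C@@H](CCO)OO1
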